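**Retrosynthetic overview**

- The dihydropyran ring (O–C4 and C1′–C5 bonds) is opened by a retro hetero-Diels–Alder reaction into 3-methylbutylidenesyncarpic acid (an enetrione 1-oxadiene) and the endocyclic E-alkene of (−)-β-caryophyllene.
- The enetrione comes from a Knoevenagel condensation of syncarpic acid with isovaleraldehyde, run in the same pot as the cycloaddition.
- Syncarpic acid comes from deacetylation of acetylsyncarpic acid, which comes from fourfold C-methylation of 2,4,6-trihydroxyacetophenone.
- Ring order: the cyclobutane and nine-membered rings are bought with caryophyllene (C1, C9 fixed), the trione ring is the former phloroglucinol ring, and the pyran ring is formed last, setting C4, C5 and C1′.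

Assumption: syncarpic acid is not treated as a catalogue item and is made in two steps; natural (−)-β-caryophyllene (1R,4E,9S) is bought; caryophyllene numbering is used for the terpene part, and C1′ is the CH that carries the isobutyl group.

**Route**

Step 1
Reactants: 1 2,4,6-trihydroxyacetophenone
Product: 2 acetylsyncarpic acid
Conditions: NaOMe (6 equiv), MeI (8 equiv), MeOH, 0 °C → reflux, 6 h; then 2 M HCl
Reagents that add atoms: methyl iodide (MeI), CI
Why: Exhaustive dearomatising C-alkylation of the phloroglucinol polyanion (SN2 on MeI), in which the acetyl group blocks the third ring carbon so that exactly two methyls enter at each free ring carbon and the ring is locked as the enolised β-triketone; no stereocentre is formed.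

Step 2
Reactants: 2 acetylsyncarpic acid
Product: 3 syncarpic acid
Conditions: 6 M aq HCl, reflux, 16 h; crystallise on cooling
Reagents that add atoms: none
Why: Acid-catalysed retro-Claisen deacylation, in which water adds to the unhindered exocyclic acetyl carbonyl and the stabilised syncarpic enol leaves, while the ring carbonyls are shielded by the neighbouring quaternary carbons; no stereocentre is involved.

Step 3
Reactants: 3 syncarpic acid; 4 isovaleraldehyde; 5 (−)-β-caryophyllene
Product: 7 tomentodione A, via 3-methylbutylidenesyncarpic acid 6 (not isolated)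
Conditions: 4 (1.5 equiv), 5 (2 equiv), EDDA (10 mol %), PhMe, sealed tube, 80 °C, 16 h, 3 added in portions; SiO2 then semi-preparative HPLC to remove the 1′-epimer (which may form in comparable amount) and minor ββ-conformer adducts
Reagents that add atoms: none
Why: Domino Knoevenagel condensation/inverse-electron-demand hetero-Diels–Alder reaction, in which the symmetric oxadiene 6 bonds through its electrophilic terminus to the less substituted C5 and through oxygen to the tertiary C4 of the strained E-alkene of 5 (the exocyclic methylene is much less reactive); suprafacial addition to the E-alkene fixes the trans ring fusion (4-CH3 anti to H-5), attack on the exposed face of the major αα/βα conformers (the face that gives natural caryophyllene β-oxide) sets 4R,5S, the alignment with isobutyl on the outside of the oxadiene and the C3/H-5 edge endo sets 1′S, and C1 and C9 are untouched.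

**Compound list**

1 | 2,4,6-trihydroxyacetophenone (phloroacetophenone) | CC(=O)c1c(O)cc(O)cc1O | starting material
2 | acetylsyncarpic acid: 2-acetyl-3-hydroxy-4,4,6,6-tetramethylcyclohex-2-ene-1,5-dione | CC(=O)C1=C(O)C(C)(C)C(=O)C(C)(C)C1=O | intermediate
3 | syncarpic acid: 3-hydroxy-4,4,6,6-tetramethylcyclohex-2-ene-1,5-dione (enol of 2,2,4,4-tetramethylcyclohexane-1,3,5-trione) | CC1(C)C(=O)C=C(O)C(C)(C)C1=O | intermediate
4 | isovaleraldehyde (3-methylbutanal) | CC(C)CC=O | starting material
5 | (−)-β-caryophyllene, (1R,4E,9S)-4,11,11-trimethyl-8-methylenebicyclo[7.2.0]undec-4-ene | C/C1=C\CCC(=C)[C@H]2CC(C)(C)[C@@H]2CC1 | starting material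
6 | 3-methylbutylidenesyncarpic acid: 2-(3-methylbutylidene)-4,4,6,6-tetramethylcyclohexane-1,3,5-trione | CC(C)CC=C1C(=O)C(C)(C)C(=O)C(C)(C)C1=O | intermediate
7 | tomentodione A: (1R,4R,5S,9S,1′S) adduct; pyran ring trans-fused to the nine-membered ring at C4 (O, CH3) and C5 (H); H-1′ anti to H-5; isobutyl on C1′; trans-fused gem-dimethylcyclobutane; exocyclic methylene at C8 | C=C1CC[C@H]2[C@H](CC(C)C)C3=C(O[C@]2(C)CC[C@@H]2[C@@H]1CC2(C)C)C(C)(C)C(=O)C(C)(C)C3=O | target

**Totals**

Total step count: 3. Longest linear sequence: 3 steps (1 → 2 → 3 → 7).

**Steps most likely to fail, with fallbacks**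

Step 3 is the most likely to fail. Free 3 can add to 6 to give the 2:1 bis-adduct, 5 can isomerise on prolonged heating, and the cycloaddition is not fully selective between 7 and its 1′-epimer. The fallback sets out from 3 and separates the condensation from the cycloaddition. Compound 3 is stirred with 4 and piperidine (1 equiv each, CH2Cl2, rt) to give the crystalline, storable Mannich base, racemic 3-hydroxy-2-[3-methyl-1-(piperidin-1-yl)butyl]-4,4,6,6-tetramethylcyclohex-2-ene-1,5-dione F1. A CH2Cl2 suspension of this is shaken with cold 1 M HCl to strip the amine, and the dried organic layer is a solution of 6 free of 3. The fallback comes back to the route at 6, which is stirred with 5 (2 equiv) without catalyst at 0 °C → 40 °C to give 7. The lower temperature and absence of 3 suppress the bis-adduct and should sharpen facial and endo/exo selectivity.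

Step 1 is next. Under- or over-methylation and O-methylation can give mixtures that are hard to separate. The fallback sets out from 1 and installs the first two ring methyls reductively. A double Mannich reaction (aq Me2NH, aq CH2O, EtOH, rt) at the two free ring positions gives 1-[3,5-bis(dimethylaminomethyl)-2,4,6-trihydroxyphenyl]ethan-1-one F2. Hydrogenolysis of the benzylic amines (H2, Pd/C, AcOH, 60 °C) gives 1-(2,4,6-trihydroxy-3,5-dimethylphenyl)ethan-1-one F3. Only two dearomatising C-methylations then remain (MeI 2.5 equiv, NaOMe 3 equiv, MeOH, reflux), both at carbons that already carry a methyl, and the fallback comes back to the route at 2.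

Step 2 is the least risky, but the retro-Claisen could stall or be accompanied by ring cleavage under prolonged hot acid. The fallback sets out from 2 and triggers the deacylation with an electrophile instead of hot acid. Bromination at the central carbon (NBS, CH2Cl2, 0 °C) gives the non-enolisable 2-acetyl-2-bromo-4,4,6,6-tetramethylcyclohexane-1,3,5-trione F4. Its acetyl group is cleaved under very mild methanolysis (K2CO3, MeOH, 0 °C) to give 2-bromo-3-hydroxy-4,4,6,6-tetramethylcyclohex-2-ene-1,5-dione F5. Reductive debromination (Zn dust, AcOH, rt) then gives syncarpic acid, and the fallback comes back to the route at 3.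

**Further compounds**

F1 | step 3 | 3-hydroxy-2-[3-methyl-1-(piperidin-1-yl)butyl]-4,4,6,6-tetramethylcyclohex-2-ene-1,5-dione (racemic) | CC(C)CC(N1CCCCC1)C1=C(O)C(C)(C)C(=O)C(C)(C)C1=O
F2 | step 1 | 1-[3,5-bis(dimethylaminomethyl)-2,4,6-trihydroxyphenyl]ethan-1-one | CC(=O)c1c(O)c(CN(C)C)c(O)c(CN(C)C)c1O
F3 | step 1 | 1-(2,4,6-trihydroxy-3,5-dimethylphenyl)ethan-1-one | CC(=O)c1c(O)c(C)c(O)c(C)c1O
F4 | step 2 | 2-acetyl-2-bromo-4,4,6,6-tetramethylcyclohexane-1,3,5-trione | CC(=O)C1(Br)C(=O)C(C)(C)C(=O)C(C)(C)C1=O
F5 | step 2 | 2-bromo-3-hydroxy-4,4,6,6-tetramethylcyclohex-2-ene-1,5-dione | OC1=C(Br)C(=O)C(C)(C)C(=O)C1(C)C
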